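**Plan**

1. Retrosynthesis: the C3=C4 double bond of the dimethoxycoumarin half is traced back to a saturated lactone carrying CO2Me on C3 and NMe2 on C4. Then O1–C8a, C4–C4a, C3–C4 and O1–C2 are cut together, which leaves 4,5-dimethoxybenzyne, DMF (the C4–H unit) and an aryloxymalonate. Last, the malonate C–O(aryl) bond is cut back to umbelliferone.
2. Enabling feature: O1 (on C8a) and C4 (on C4a) are ortho neighbours on the benzo ring, and the 6,7-dimethoxy pattern is mirror-symmetric about the C4a–C8a bond, so one symmetrical aryne can take both bonds with no regiochemical question.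
3. Forward order: the umbelliferone bicycle is bought intact and joined through its 7-oxygen to the malonate carbon (the future C3). The second pyranone ring is then closed onto the aryne-derived benzene ring in one three-component operation and aromatised in the last step.
4. Stereochemistry: the target is achiral. The two sp3 centres (C3, C4) that arise in the annulation are formed without control and both vanish in the final dealkoxycarbonylative elimination.

Key step: step 2

Remark on the chemistry: umbelliferone, dimethyl bromomalonate, the silyl triflate aryne precursor and DMF are taken as purchased; the annulation product is carried on as its mixture of diastereomers.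

**Route**

Step 1
Reactants: 1 umbelliferone (7-hydroxy-2H-chromen-2-one); 2 dimethyl bromomalonate
Product: 3 dimethyl 2-[(2-oxo-2H-chromen-7-yl)oxy]propanedioate
Conditions: K2CO3 (1.5 equiv), 2 (1.0 equiv), acetone, reflux
Reagents that add atoms: none
Why: Williamson-type O-alkylation (SN2) of the acidic coumarin phenoxide at the doubly activated bromide, under carbonate/acetone conditions that leave the lactone closed; keeping 2 at one equivalent limits further reaction of the acidic product.

Step 2
Reactants: 3 dimethyl 2-[(2-oxo-2H-chromen-7-yl)oxy]propanedioate; 4 4,5-dimethoxy-2-(trimethylsilyl)phenyl trifluoromethanesulfonate; 5 N,N-dimethylformamide (also the solvent)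
Product: 10 methyl 4-(dimethylamino)-6,7-dimethoxy-2-oxo-3-[(2-oxo-2H-chromen-7-yl)oxy]chromane-3-carboxylate (racemic mixture of diastereomers), via 4,5-dimethoxybenzyne 6 (not isolated), via benzoxete aminal 7 (not isolated), via quinone methide iminium phenoxide 8 (not isolated), via Mannich adduct 9 (not isolated)
Conditions: CsF (4 equiv), DMF (solvent), rt, slow addition of 4 (1.5 equiv)
Reagents that add atoms: none
Why: Proposed new method: fluoride removes the silyl group of 4 and triflate departs to give aryne 6, which adds [2+2] across the C=O bond of 5 to benzoxete 7 (bonds C8a–O1 and C4a–C4) and ring-opens to the iminium phenoxide 8; the carbanion of 3, formed by fluoride, adds to the iminium carbon (bond C4–C3) to give 9, whose phenoxide then displaces methoxide from one ester (bond O1–C2). The closest known reaction type is the three-component coupling of arynes, DMF and active methylene compounds to coumarins, together with the trapping of the same intermediate by alpha-chloromalonate methines; new here is a methine malonate that carries no leaving group, so the sequence has to end at the saturated 4-amino lactone. The pyranone, the only ring formed, closes by 6-exo-trig acyl substitution, favoured by the fully substituted C3. The two new centres C3 and C4 are set without control (racemic mixture of diastereomers), which is harmless because both become sp2 in step 3. The step needs chemoselectivity for insertion into DMF over direct arylation of the malonate anion and over attack on the lactone of 3; DMF as solvent, slow release of 6 by sparingly soluble CsF and the mild basicity of fluoride should secure it, and the symmetry of 6 leaves no regiochemical choice.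

Step 3
Reactants: 10 methyl 4-(dimethylamino)-6,7-dimethoxy-2-oxo-3-[(2-oxo-2H-chromen-7-yl)oxy]chromane-3-carboxylate
Product: 13 daphnoretin methyl ether (6,7-dimethoxy-3-[(2-oxo-2H-chromen-7-yl)oxy]-2H-chromen-2-one), via lithium carboxylate 11 (not isolated), via 4-amino lactone 12 (not isolated)
Conditions: LiCl (2 equiv), H2O (2 equiv), DMSO, 130 °C
Reagents that add atoms: none
Why: Krapcho dealkoxycarbonylation, in which chloride removes the ester methyl by SN2, carboxylate 11 loses CO2 to the lactone enolate, and protonation gives Mannich base 12, which loses dimethylamine by E1cB beta-elimination driven by formation of the aromatic coumarin; the aryl lactones offer chloride no sp3 carbon and both transient stereocentres become sp2.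

**Compound list**

1 | umbelliferone (7-hydroxy-2H-chromen-2-one) | Oc1ccc2ccc(=O)oc2c1 | starting material
2 | dimethyl bromomalonate (dimethyl 2-bromopropanedioate) | COC(=O)C(Br)C(=O)OC | starting material
3 | dimethyl 2-[(2-oxo-2H-chromen-7-yl)oxy]propanedioate | COC(=O)C(Oc1ccc2ccc(=O)oc2c1)C(=O)OC | intermediate
4 | 4,5-dimethoxy-2-(trimethylsilyl)phenyl trifluoromethanesulfonate | COc1cc(OS(=O)(=O)C(F)(F)F)c(cc1OC)[Si](C)(C)C | starting material
5 | N,N-dimethylformamide | CN(C)C=O | starting material
6 | 4,5-dimethoxybenzyne (1,2-didehydro-4,5-dimethoxybenzene; not isolated) | COC1=CC#CC=C1OC | intermediate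
7 | 4,5-dimethoxy-N,N-dimethyl-2H-1-benzoxet-2-amine (benzoxete aminal, racemic; not isolated) | CN(C)C1Oc2cc(OC)c(OC)cc12 | intermediate
8 | 2-[(dimethyliminio)methyl]-4,5-dimethoxyphenolate (zwitterionic form of the ortho-quinone methide; not isolated) | C[N+](C)=Cc1cc(OC)c(OC)cc1[O-] | intermediate
9 | dimethyl 2-[(dimethylamino)(2-hydroxy-4,5-dimethoxyphenyl)methyl]-2-[(2-oxo-2H-chromen-7-yl)oxy]propanedioate (Mannich adduct, racemic; not isolated) | COC(=O)C(Oc1ccc2ccc(=O)oc2c1)(C(=O)OC)C(N(C)C)c1cc(OC)c(OC)cc1O | intermediate
10 | methyl 4-(dimethylamino)-6,7-dimethoxy-2-oxo-3-[(2-oxo-2H-chromen-7-yl)oxy]chromane-3-carboxylate (racemic mixture of diastereomers) | COC(=O)C1(Oc2ccc3ccc(=O)oc3c2)C(N(C)C)c2cc(OC)c(OC)cc2OC1=O | intermediate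
11 | lithium 4-(dimethylamino)-6,7-dimethoxy-2-oxo-3-[(2-oxo-2H-chromen-7-yl)oxy]chromane-3-carboxylate (mixture of diastereomers; not isolated) | [Li+].[O-]C(=O)C1(Oc2ccc3ccc(=O)oc3c2)C(N(C)C)c2cc(OC)c(OC)cc2OC1=O | intermediate
12 | 4-(dimethylamino)-6,7-dimethoxy-3-[(2-oxo-2H-chromen-7-yl)oxy]chroman-2-one (mixture of diastereomers; not isolated) | CN(C)C1C(Oc2ccc3ccc(=O)oc3c2)C(=O)Oc2cc(OC)c(OC)cc12 | intermediate
13 | daphnoretin methyl ether (6,7-dimethoxy-3-[(2-oxo-2H-chromen-7-yl)oxy]-2H-chromen-2-one) | COc1cc2cc(Oc3ccc4ccc(=O)oc4c3)c(=O)oc2cc1OC | target

**Count**

Total steps: 3. Longest linear sequence: 3 steps (1 → 3 → 10 → 13).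

**Steps most likely to fail, with fallbacks**

1. Step 2 (proposed new method).
   - Risk: the fully substituted carbanion of 3 may add to 8 too slowly. Then 8 is consumed by a second aryne or by traces of water, or the malonate anion is arylated directly by 6. Ring closure of 9 may also stall at the open phenol.
   - Fallback (known chemistry, sets out from 3, 4 and 5, returns at 13): the aryne insertion is run without the malonate and quenched with water (CsF, DMF, rt; then H2O). This is the known aryne formylation; it passes through 6, 7 and 8 and hydrolyses 8 to 2-hydroxy-4,5-dimethoxybenzaldehyde F1. Separately, 3 is hydrolysed and decarboxylated (6 M HCl, AcOH, reflux) through 2-[(2-oxo-2H-chromen-7-yl)oxy]propanedioic acid F2 to 2-[(2-oxo-2H-chromen-7-yl)oxy]acetic acid F3. Perkin condensation of F1 with F3 (Ac2O, Et3N, 120 °C), the classical entry to 3-aryloxycoumarins, forms C3–C4 and O1–C2 and gives 13 directly, so 10 and step 3 are bypassed.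

2. Step 3.
   - Risk: SN2 demethylation of the hindered ester is slow. Retro-Mannich fragmentation of 10, opening of the aryl lactones by the hydroxide formed, or halide demethylation of the C7 methoxy group on prolonged heating may compete.
   - Fallback (sets out from 10, returns at 13): the ester is removed by acid hydrolysis instead of halide dealkylation (6 M HCl, AcOH, reflux). The amine stays protonated, which blocks the retro-Mannich path and makes it a better leaving group. The methyl ester is hydrolysed to 4-(dimethylamino)-6,7-dimethoxy-2-oxo-3-[(2-oxo-2H-chromen-7-yl)oxy]chromane-3-carboxylic acid F4, which decarboxylates thermally to 12 and loses dimethylamine (as its hydrochloride) to give 13.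

3. Step 1.
   - Risk: bromine transfer from 2 to the phenoxide or to the acidic product, and a second alkylation of deprotonated 3, may erode the mono-ether.
   - Fallback (sets out from 1, returns at 3): base-free carbenoid O–H insertion. Purchased dimethyl diazomalonate is decomposed with Rh2(OAc)4 (1 mol %) in 1,2-dichloroethane at 80 °C in the presence of 1. The rhodium carbenoid inserts into the phenolic O–H bond to give 3 with no halide or base present and without making any new intermediate.

**Further compounds**

F1 | step 2 | 2-hydroxy-4,5-dimethoxybenzaldehyde | COc1cc(O)c(C=O)cc1OC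
F2 | step 2 | 2-[(2-oxo-2H-chromen-7-yl)oxy]propanedioic acid | OC(=O)C(Oc1ccc2ccc(=O)oc2c1)C(O)=O
F3 | step 2 | 2-[(2-oxo-2H-chromen-7-yl)oxy]acetic acid | OC(=O)COc1ccc2ccc(=O)oc2c1
F4 | step 3 | 4-(dimethylamino)-6,7-dimethoxy-2-oxo-3-[(2-oxo-2H-chromen-7-yl)oxy]chromane-3-carboxylic acid | CN(C)C1c2cc(OC)c(OC)cc2OC(=O)C1(Oc1ccc2ccc(=O)oc2c1)C(O)=O
F0 | step 1 | none | none
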